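**Retrosynthetic overview**
- The strategy rests on ring A. Its quaternary, methyl-bearing C10 lies para to the oxygenated C3, and the neighbouring C4 carries the oxidised carbon C19. Ring A (C1–C5, C10) is therefore traced back to an aromatic 5-methylsalicylate whose phenolate para carbon is a latent C10 nucleophile.
- The key disconnection is C9–C10. A C7 allylic carbonate is ionised by zerovalent palladium and C10 attacks C9. This closes ring B, the only ring formed in the route since ring A is the arene, and leaves C7=C8 in place.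
- The C6–C7 bond comes from lateral lithiation of the salicylate C6 methyl and acylation with a citronellol-derived enoyl Weinreb amide. A CBS reduction sets C7. The ketone is reached directly, so no lactone has to be opened against its equilibrium.
- After ring closure: C1=C2 hydrogenation, Li/NH3 reductive methylation (C5, C4), C2 hydroxylation, axial C3 reduction, C19 and C15 oxidation-level adjustment, C2 acetylation.

Key step: step 12

Remark: labdane numbering (C1–C20) is used for all compounds. The target is read as (2S,3R,4S,5S,9R,10S,13R), an ent-labdane. C20, C19 (CHO) and the C9 side chain lie on one face; H-5, H-9, C18, 2-OAc and 3-OH lie on the other.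

**Step 1**
Reactants: 1 2,3-dimethylbenzoic acid
Product: 2 6-hydroxy-2,3-dimethylbenzoic acid
Conditions: Pd(OAc)2 (10 mol %), KOAc, O2 (5 atm), DMA, 115 °C; aq HCl
Reagents that add atoms: dioxygen, O=O
Why: Carboxylate-directed ortho C–H hydroxylation by divalent palladium under O2 finds only one free ortho C–H (the later C3), so a single salicylic acid is expected.

**Step 2**
Reactants: 2 6-hydroxy-2,3-dimethylbenzoic acid
Product: 3 methyl 6-hydroxy-2,3-dimethylbenzoate
Conditions: MeI, KHCO3, DMF, 25 °C
Reagents that add atoms: iodomethane, CI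
Why: SN2 O-alkylation of the carboxylate esterifies a di-ortho-substituted acid that resists Fischer esterification, while the weak base leaves the hydrogen-bonded phenol protonated and unalkylated.

**Step 3**
Reactants: 3 methyl 6-hydroxy-2,3-dimethylbenzoate
Product: 4 methyl 6-(tert-butyldimethylsilyloxy)-2,3-dimethylbenzoate
Conditions: TBSCl, imidazole, DMF, 25 °C
Reagents that add atoms: tert-butyldimethylsilyl chloride, CC(C)(C)[Si](C)(C)Cl
Why: Imidazole-promoted silylation masks the phenol for the strong-base step, and an aryl TBS ether can later be removed selectively beside an alkyl TIPS ether.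

**Step 4**
Reactants: 5 (R)-citronellol
Product: 6 (3R)-3,7-dimethyloct-6-en-1-yl triisopropylsilyl ether
Conditions: TIPSCl, imidazole, CH2Cl2, 0 → 25 °C
Reagents that add atoms: triisopropylsilyl chloride, CC(C)[Si](Cl)(C(C)C)C(C)C
Why: Routine silylation of the primary alcohol (the later C15) installs a group that survives base, hydride, dissolving metal and buffered fluoride, and C13 is not touched.

**Step 5**
Reactants: 6 (3R)-3,7-dimethyloct-6-en-1-yl triisopropylsilyl ether
Product: 8 (4R)-4-methyl-6-(triisopropylsilyloxy)hexanal, via secondary ozonide 7 (not isolated)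
Conditions: O3, CH2Cl2, −78 °C; Me2S, −78 → 25 °C
Reagents that add atoms: ozone, [O-][O+]=O
Why: Ozonolysis with reductive work-up cleaves the only alkene and gives the aldehyde carbon that becomes C9.

**Step 6**
Reactants: 8 (4R)-4-methyl-6-(triisopropylsilyloxy)hexanal; 9 ethyl 2-(triphenylphosphoranylidene)propanoate
Product: 10 ethyl (2E,6R)-2,6-dimethyl-8-(triisopropylsilyloxy)oct-2-enoate
Conditions: toluene, 80 °C
Reagents that add atoms: none
Why: The Wittig reaction of a stabilised α-methyl ylide is reliably E-selective, which places C11 trans to the carbonyl carbon C7 across C8=C9.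

**Step 7**
Reactants: 10 ethyl (2E,6R)-2,6-dimethyl-8-(triisopropylsilyloxy)oct-2-enoate
Product: 11 (2E,6R)-N-methoxy-N,2,6-trimethyl-8-(triisopropylsilyloxy)oct-2-enamide
Conditions: MeNH(OMe)·HCl, i-PrMgCl, THF, −20 → 0 °C
Reagents that add atoms: N,O-dimethylhydroxylamine hydrochloride, CNOC.Cl
Why: Weinreb amide synthesis by aminolysis of the ester with the magnesium amide is established for enoates and proceeds without conjugate addition or alkene isomerisation.

**Step 8**
Reactants: 4 methyl 6-(tert-butyldimethylsilyloxy)-2,3-dimethylbenzoate; 11 (2E,6R)-N-methoxy-N,2,6-trimethyl-8-(triisopropylsilyloxy)oct-2-enamide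
Product: 13 methyl 6-(tert-butyldimethylsilyloxy)-3-methyl-2-[(3E,7R)-3,7-dimethyl-2-oxo-9-(triisopropylsilyloxy)non-3-en-1-yl]benzoate, via lithiated toluate 12 (not isolated)
Conditions: LiN(i-Pr)2 (2.1 equiv), THF, −78 °C; 11; AcOH, −78 °C
Reagents that add atoms: none
Why: In this lateral lithiation only the methyl ortho to the ester is acidified, acylation by the Weinreb amide stops at the ketone through the chelated tetrahedral adduct, the α-methyl group and low temperature disfavour 1,4-addition, and the second equivalent of base takes up the acidic product.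

**Step 9**
Reactants: 13 the C7 ketone
Product: 14 methyl 6-(tert-butyldimethylsilyloxy)-3-methyl-2-[(2R,3E,7R)-2-hydroxy-3,7-dimethyl-9-(triisopropylsilyloxy)non-3-en-1-yl]benzoate
Conditions: (S)-Me-CBS (20 mol %), BH3·SMe2, THF, −30 °C; MeOH
Reagents that add atoms: none
Why: In the Corey–Bakshi–Shibata reduction the α-branched alkenyl group acts as the large substituent and CH2Ar as the small one, so the (S)-oxazaborolidine should give the 7R allylic alcohol (the sense known for acetophenone), and the volatile boron by-products allow it to be carried on crude without a basic wash.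

**Step 10**
Reactants: 14 the (7R)-allylic alcohol
Product: 15 methyl 6-(tert-butyldimethylsilyloxy)-2-[(2R,3E,7R)-2-(methoxycarbonyloxy)-3,7-dimethyl-9-(triisopropylsilyloxy)non-3-en-1-yl]-3-methylbenzoate
Conditions: ClCO2Me, pyridine, DMAP (cat.), CH2Cl2, 0 °C
Reagents that add atoms: methyl chloroformate, COC(=O)Cl
Why: O-acylation by the chloroformate under weakly basic conditions should be faster than attack of the neutral C7 hydroxyl on the doubly ortho-flanked ester, so the alcohol is capped before it can lactonise, with C7 unchanged.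

**Step 11**
Reactants: 15 the silyl-protected carbonate
Product: 16 methyl 6-hydroxy-2-[(2R,3E,7R)-2-(methoxycarbonyloxy)-3,7-dimethyl-9-(triisopropylsilyloxy)non-3-en-1-yl]-3-methylbenzoate
Conditions: Bu4NF, AcOH, THF, 0 °C
Reagents that add atoms: none
Why: Buffered fluoride cleaves the aryl silyl ether far faster than the hindered primary TIPS ether, and the near-neutral medium leaves the allylic carbonate and the ester intact.

**Step 12**
Reactants: 16 the salicylate allylic carbonate
Product: 17 methyl (9R,10S,13R)-3-oxo-15-(triisopropylsilyloxy)-18-norlabda-1,4,7-trien-19-oate (cross-conjugated dienone)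
Conditions: Pd2(dba)3·CHCl3 (2.5 mol %), PPh3 (12 mol %), CH2Cl2 (0.01 M), 25 → 40 °C
Reagents that add atoms: none
Why: Zerovalent palladium ionises the C7 carbonate anti to the leaving group, CO2 is lost and the methoxide so formed deprotonates the phenol, so that a cationic η3-allyl (C7–C8–C9) and its phenolate arise without added base, and the phenolate para carbon C10 then attacks C9 anti to the metal. The closest known reaction type is the palladium-catalysed intramolecular allylic alkylative dearomatisation (ipso-Friedel–Crafts type) of para-substituted phenols bearing allylic carbonates, and closure from a meta tether onto a methyl-bearing para carbon is the ring pattern known from arylative dearomative cyclisations. Ring B closes in a 6-endo mode with respect to the allyl unit, since C7, C8 and C9 all become ring members and the new C7=C8 bond is endocyclic; the only alternative, attack at C7, would be a 4-exo closure to a cyclobutane, and the required allyl isomer with C6 anti is reached directly from the reactive rotamer or by π–σ–π exchange through C7, which leaves the stereochemical relay intact and is eased by the C17 methyl on the central allyl carbon. C9 is set by the double inversion (net retention, formally a syn SN2′ process), so that the 7R carbonate with the E alkene (C11 syn on the allyl) delivers 9R. C10 is set by the half-chair transition state that this trajectory enforces, with the C11 chain pseudo-equatorial and C20 anti to H-9, which gives 10S with C20 and the chain cis. The step needs C10 rather than C4 or oxygen as the nucleophilic site: O-alkylation would demand a meta-bridged ring, and attack through C4 builds a crowded quaternary β-keto ester carbon in a linearly conjugated dienone whose doubly activated allylic C4–C9 bond should be re-ionised by the catalyst, so that the cross-conjugated dienone 17 is the expected sink.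

**Step 13**
Reactants: 17 the cross-conjugated dienone
Product: 18 methyl (9R,10S,13R)-3-oxo-15-(triisopropylsilyloxy)-18-norlabda-4,7-dien-19-oate
Conditions: H2 (1 atm), RhCl(PPh3)3 (10 mol %), toluene–EtOH, 25 °C
Reagents that add atoms: none
Why: Homogeneous hydrogenation with RhCl(PPh3)3 discriminates by substitution, so, as with steroidal 1,4-dien-3-ones, only the disubstituted C1=C2 is saturated, and removing this alkene first avoids reductive C9–C10 fragmentation of the dienone in the next step.

**Step 14**
Reactants: 18 the enone ester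
Product: 20 methyl (4S,5S,9R,10S,13R)-3-oxo-15-(triisopropylsilyloxy)labd-7-en-19-oate, via lithium enolate 19 (not isolated)
Conditions: Li, NH3(l)–THF, t-BuOH (1 equiv), −78 °C; NH3 off; MeI, THF, 0 → 25 °C
Reagents that add atoms: iodomethane, CI
Why: Dissolving-metal conjugate reduction with enolate trapping (reductive alkylation) is the classical entry to 4-methyl-4-carboalkoxy-3-decalones: the C5 carbanion is protonated axially, anti to C20, to give the trans fusion (5S), and the β-keto ester enolate 19 is methylated on the face away from the axial C20, so that C18 becomes equatorial and the ester C19 axial (4S).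

**Step 15**
Reactants: 20 the trans-decalin keto ester
Product: 22 methyl (2S,4S,5S,9R,10S,13R)-2-hydroxy-3-oxo-15-(triisopropylsilyloxy)labd-7-en-19-oate, via potassium enolate 21 (not isolated)
Conditions: KN(SiMe3)2, THF, −78 °C; 2-(phenylsulfonyl)-3-phenyloxaziridine; AcOH
Reagents that add atoms: 2-(phenylsulfonyl)-3-phenyloxaziridine, O=S(=O)(c1ccccc1)N1OC1c1ccccc1
Why: Davis oxidation of the only possible enolate (towards C2, as C4 is quaternary) takes place on the ring face opposite the axial C20 and C19 groups, gives the equatorial 2S hydroxyl, which is also the more stable epimer, and spares the C7=C8 alkene.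

**Step 16**
Reactants: 22 the 2-hydroxy-3-ketone
Product: 23 methyl (2S,3R,4S,5S,9R,10S,13R)-2,3-dihydroxy-15-(triisopropylsilyloxy)labd-7-en-19-oate
Conditions: Li[HB(s-Bu)3], THF, −78 °C; H2O2, aq NaOH, 0 °C
Reagents that add atoms: none
Why: A bulky trialkylborohydride follows the equatorial trajectory because the axial one is closed by the syn-axial H-1 and H-5, as in the known conversion of 4,4-disubstituted 3-oxo terpenoid A rings into axial alcohols, and so should give the axial 3R hydroxyl cis to the C2 oxygen.

**Step 17**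
Reactants: 23 the cis-2,3-diol
Product: 24 methyl (2S,3R,4S,5S,9R,10S,13R)-2,3-(isopropylidenedioxy)-15-(triisopropylsilyloxy)labd-7-en-19-oate
Conditions: Me2C(OMe)2, PPTS, CH2Cl2, 25 °C
Reagents that add atoms: 2,2-dimethoxypropane, COC(C)(C)OC
Why: Transacetalisation closes a dioxolane readily on an axial/equatorial cis-diol, and the mild acid leaves the TIPS ether and the trisubstituted alkene alone.

**Step 18**
Reactants: 24 the acetonide ester
Product: 25 (2S,3R,4R,5S,9R,10S,13R)-2,3-(isopropylidenedioxy)-15-(triisopropylsilyloxy)labd-7-en-19-ol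
Conditions: LiAlH4, THF, 0 → 65 °C
Reagents that add atoms: none
Why: Hydride reduction with LiAlH4 at elevated temperature is the standard way to reduce hindered axial C4 esters of decalins, and acetonide, silyl ether and alkene are inert to it (the C4 descriptor changes by priority only).

**Step 19**
Reactants: 25 the C19 alcohol
Product: 26 (2S,3R,4S,5S,9R,10S,13R)-2,3-(isopropylidenedioxy)-15-(triisopropylsilyloxy)labd-7-en-19-al
Conditions: Dess–Martin periodinane, CH2Cl2, 0 → 25 °C
Reagents that add atoms: none
Why: Dess–Martin oxidation converts neopentyl primary alcohols cleanly into aldehydes, and the aldehyde formed has no α-hydrogen and cannot epimerise.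

**Step 20**
Reactants: 26 the C19 aldehyde
Product: 27 (2S,3R,4S,5S,9R,10S,13R)-15-hydroxy-2,3-(isopropylidenedioxy)labd-7-en-19-al
Conditions: Bu4NF, THF, 25 °C
Reagents that add atoms: none
Why: Fluoride desilylation frees C15–OH, while the non-enolisable aldehyde is base-tolerant and retro-aldol cleavage is blocked because O-3 is tied up in the acetonide.

**Step 21**
Reactants: 27 the C15 alcohol
Product: 28 (2S,3R,4S,5S,9R,10S,13R)-2,3-(isopropylidenedioxy)-19-oxolabd-7-en-15-oic acid
Conditions: TEMPO (20 mol %), PhI(OAc)2, MeCN–H2O, 25 °C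
Reagents that add atoms: water, O
Why: The aqueous TEMPO/PhI(OAc)2 oxidation takes an unhindered primary alcohol to the acid through the aldehyde hydrate, whereas the axial, α-quaternary C19 aldehyde hardly hydrates and is too hindered for the oxoammonium salt, so it should stay at the aldehyde level.

**Step 22**
Reactants: 28 the acetonide acid
Product: 29 (2S,3R,4S,5S,9R,10S,13R)-2,3-dihydroxy-19-oxolabd-7-en-15-oic acid
Conditions: AcOH–H2O (4:1), 45 °C
Reagents that add atoms: none
Why: Mild acid hydrolysis removes the acetonide without migration of the C7=C8 alkene and without the base that could trigger retro-aldol cleavage of the freed β-hydroxy aldehyde.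

**Step 23**
Reactants: 29 the diol acid
Product: 30 (2S,3R,4S,5S,9R,10S,13R)-2-acetoxy-3-hydroxy-19-oxolabd-7-en-15-oic acid (target)
Conditions: Ac2O, pyridine, CH2Cl2, 0 °C; aq work-up
Reagents that add atoms: acetic anhydride, CC(=O)OC(C)=O
Why: Sterically controlled acetylation picks the equatorial C2 hydroxyl over the axial C3 hydroxyl next to the quaternary C4, and aqueous work-up hydrolyses any mixed anhydride formed at C15.

**Compound list**
1 | 2,3-dimethylbenzoic acid | Cc1cccc(C(=O)O)c1C | starting material
2 | 6-hydroxy-2,3-dimethylbenzoic acid | Cc1ccc(O)c(C(=O)O)c1C | intermediate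
3 | methyl 6-hydroxy-2,3-dimethylbenzoate | COC(=O)c1c(O)ccc(C)c1C | intermediate
4 | methyl 6-(tert-butyldimethylsilyloxy)-2,3-dimethylbenzoate | COC(=O)c1c(O[Si](C)(C)C(C)(C)C)ccc(C)c1C | intermediate
5 | (R)-citronellol | C[C@H](CCC=C(C)C)CCO | starting material
6 | (R)-citronellol TIPS ether | CC(C)=CCC[C@@H](C)CCO[Si](C(C)C)(C(C)C)C(C)C | intermediate
7 | secondary ozonide of 6 (not isolated) | CC1(C)OOC(CC[C@@H](C)CCO[Si](C(C)C)(C(C)C)C(C)C)O1 | intermediate
8 | (4R)-4-methyl-6-(triisopropylsilyloxy)hexanal | O=CCC[C@@H](C)CCO[Si](C(C)C)(C(C)C)C(C)C | intermediate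
9 | ethyl 2-(triphenylphosphoranylidene)propanoate | CCOC(=O)C(C)=P(c1ccccc1)(c1ccccc1)c1ccccc1 | starting material
10 | ethyl (2E,6R)-2,6-dimethyl-8-(triisopropylsilyloxy)oct-2-enoate | CCOC(=O)/C(C)=C/CC[C@@H](C)CCO[Si](C(C)C)(C(C)C)C(C)C | intermediate
11 | (2E,6R) Weinreb amide | CON(C)C(=O)/C(C)=C/CC[C@@H](C)CCO[Si](C(C)C)(C(C)C)C(C)C | intermediate
12 | lithiated toluate, C6 benzylic lithium species (not isolated) | [Li]Cc1c(C)ccc(O[Si](C)(C)C(C)(C)C)c1C(=O)OC | intermediate
13 | C7 ketone (8E,13R) | COC(=O)c1c(O[Si](C)(C)C(C)(C)C)ccc(C)c1CC(=O)/C(C)=C/CC[C@@H](C)CCO[Si](C(C)C)(C(C)C)C(C)C | intermediate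
14 | (7R,13R) allylic alcohol | COC(=O)c1c(O[Si](C)(C)C(C)(C)C)ccc(C)c1C[C@@H](O)/C(C)=C/CC[C@@H](C)CCO[Si](C(C)C)(C(C)C)C(C)C | intermediate
15 | (7R,13R) allylic methyl carbonate, aryl TBS ether | COC(=O)c1c(O[Si](C)(C)C(C)(C)C)ccc(C)c1C[C@@H](OC(=O)OC)/C(C)=C/CC[C@@H](C)CCO[Si](C(C)C)(C(C)C)C(C)C | intermediate
16 | (7R,13R) salicylate allylic carbonate, free phenol (key-step precursor) | COC(=O)c1c(O)ccc(C)c1C[C@@H](OC(=O)OC)/C(C)=C/CC[C@@H](C)CCO[Si](C(C)C)(C(C)C)C(C)C | intermediate
17 | (9R,10S,13R) bicyclic cross-conjugated dienone ester (key-step product) | C1=C[C@@]2(C)[C@H](CC[C@@H](C)CCO[Si](C(C)C)(C(C)C)C(C)C)C(C)=CCC2=C(C(=O)OC)C1=O | intermediate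
18 | (9R,10S,13R) 4-en-3-one ester | C1C[C@@]2(C)[C@H](CC[C@@H](C)CCO[Si](C(C)C)(C(C)C)C(C)C)C(C)=CCC2=C(C(=O)OC)C1=O | intermediate
19 | lithium enolate of the trans-fused β-keto ester (not isolated) | C1C[C@@]2(C)[C@H](CC[C@@H](C)CCO[Si](C(C)C)(C(C)C)C(C)C)C(C)=CC[C@@H]2C(C(=O)OC)=C1O[Li] | intermediate
20 | (4S,5S,9R,10S,13R) 3-oxo-labd-7-en-19-oate | C1C[C@@]2(C)[C@H](CC[C@@H](C)CCO[Si](C(C)C)(C(C)C)C(C)C)C(C)=CC[C@@H]2[C@](C)(C(=O)OC)C1=O | intermediate
21 | potassium C2 enolate of 20 (not isolated) | C=1C[C@@]2(C)[C@H](CC[C@@H](C)CCO[Si](C(C)C)(C(C)C)C(C)C)C(C)=CC[C@@H]2[C@](C)(C(=O)OC)C=1O[K] | intermediate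
22 | (2S) 2-hydroxy-3-oxo ester | O[C@H]1C[C@@]2(C)[C@H](CC[C@@H](C)CCO[Si](C(C)C)(C(C)C)C(C)C)C(C)=CC[C@@H]2[C@](C)(C(=O)OC)C1=O | intermediate
23 | (2S,3R) cis-diol ester | O[C@H]1C[C@@]2(C)[C@H](CC[C@@H](C)CCO[Si](C(C)C)(C(C)C)C(C)C)C(C)=CC[C@@H]2[C@](C)(C(=O)OC)[C@H]1O | intermediate
24 | 2,3-acetonide ester | CC1(C)O[C@H]2C[C@@]3(C)[C@H](CC[C@@H](C)CCO[Si](C(C)C)(C(C)C)C(C)C)C(C)=CC[C@@H]3[C@](C)(C(=O)OC)[C@H]2O1 | intermediate
25 | 2,3-acetonide 19-ol | CC1(C)O[C@H]2C[C@@]3(C)[C@H](CC[C@@H](C)CCO[Si](C(C)C)(C(C)C)C(C)C)C(C)=CC[C@@H]3[C@](C)(CO)[C@H]2O1 | intermediate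
26 | 2,3-acetonide 19-al | CC1(C)O[C@H]2C[C@@]3(C)[C@H](CC[C@@H](C)CCO[Si](C(C)C)(C(C)C)C(C)C)C(C)=CC[C@@H]3[C@](C)(C=O)[C@H]2O1 | intermediate
27 | 2,3-acetonide 19-al 15-ol | CC1(C)O[C@H]2C[C@@]3(C)[C@H](CC[C@@H](C)CCO)C(C)=CC[C@@H]3[C@](C)(C=O)[C@H]2O1 | intermediate
28 | 2,3-acetonide 19-al 15-oic acid | CC1(C)O[C@H]2C[C@@]3(C)[C@H](CC[C@@H](C)CC(=O)O)C(C)=CC[C@@H]3[C@](C)(C=O)[C@H]2O1 | intermediate
29 | 2,3-dihydroxy-19-oxolabd-7-en-15-oic acid | O[C@H]1C[C@@]2(C)[C@H](CC[C@@H](C)CC(=O)O)C(C)=CC[C@@H]2[C@](C)(C=O)[C@H]1O | intermediate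
30 | CNP0180877.1, 2-acetoxy-3-hydroxy-19-oxolabd-7-en-15-oic acid | CC(=O)O[C@H]1C[C@@]2(C)[C@H](CC[C@@H](C)CC(=O)O)C(C)=CC[C@@H]2[C@](C)(C=O)[C@H]1O | target

Total step count: 23.
Longest linear sequence: 20 steps (steps 4–23, from (R)-citronellol).

**Steps most likely to fail**

**Step 12.**
- What may go wrong:
  - The endo attack on the allyl complex may be slow, so that β-hydride elimination to dienes takes over.
  - C-alkylation through the ester-bearing C4 may compete.
  - A long-lived allyl complex may lose the C7-to-C9 relay by metal–metal exchange.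
  - A boat-like transition state may bring in the wrong arene face.
- Fallback, from 14 back to 17: the external carbonate is given up and the C19 carboxylate is made the leaving group.
  - K2CO3 in MeOH removes the aryl silyl group from 14. After concentration and brief warming in toluene with catalytic DBU, the C7 hydroxyl closes on C19 to give the phenolic allylic lactone F1.
  - Pd2(dba)3·CHCl3 with dppb and Cs2CO3 in THF then ionises the allylic C7–O bond of F1 anti. This releases a phenolate–carboxylate dianion.
  - The carboxylate no longer drains charge from the ring as the ester does, and it shields C4. Its return to C7 only regenerates F1.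
  - Attack of C10 at C9 gives the dienone carboxylic acid F2, which Me3SiCHN2 in toluene–MeOH esterifies to 17.

**Step 16.**
- What may go wrong:
  - The hydride has to arrive from the face that carries the axial C19 ester, so facial selectivity may be poor or reversed.
  - The basic reagent may cause ketol transposition.
- Fallback, from 20 back to 25: reagent control is replaced by internal hydride delivery from C19.
  - TESOTf/Et3N converts 20 into the C2=C3 triethylsilyl enol ether F3.
  - LiAlH4 reduces its ester to the 19-hydroxy enol ether F4.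
  - Rubottom oxidation with one equivalent of dimethyldioxirane at −78 °C, on the face opposite C20, gives after silyl migration the 2-triethylsilyloxy-3-oxo-19-ol F5.
  - Evans–Saksena reduction with Me4N[HB(OAc)3] in MeCN–AcOH binds boron to the axial C19 oxygen and delivers hydride to C3 from that face. This gives the axial alcohol in the 3,19-diol F6.
  - PPTS in MeOH removes the silyl group to give the 2,3,19-triol F7.
  - Me2C(OMe)2/PPTS closes the only possible acetonide, because O-3 and C19 are antiperiplanar, and gives 25.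

**Step 10 (together with the handling of 14 from step 9).**
- What may go wrong: the free C7 hydroxyl may lactonise onto the neighbouring ester before or during acylation.
- Fallback, from 13 back to 15: a free C7 alcohol is avoided altogether.
  - KN(SiMe3)2 and then ClCO2Me O-acylate the benzylic enolate of 13 to the (Z)-dienyl enol carbonate F8.
  - Asymmetric hydrogenation with [Rh(cod)(Et-DuPhos)]BF4 and H2 follows. The ligand antipode that delivers 7R is fixed in a test run.
  - This hydrogenation saturates only the chelating enol-carbonate C6=C7 bond, as known for dienyl esters, and gives the allylic carbonate 15 directly.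

**Further compounds**
F1 | step 12 | (7R,13R) phenolic allylic lactone (8-hydroxy-5-methyl-3-alkenyl-3,4-dihydroisocoumarin) | Cc1ccc(O)c2c1C[C@@H](OC2=O)/C(C)=C/CC[C@@H](C)CCO[Si](C(C)C)(C(C)C)C(C)C
F2 | step 12 | (9R,10S,13R) dienone carboxylic acid | C1=C[C@@]2(C)[C@H](CC[C@@H](C)CCO[Si](C(C)C)(C(C)C)C(C)C)C(C)=CCC2=C(C(=O)O)C1=O
F3 | step 16 | C2=C3 triethylsilyl enol ether of 20 | C=1C[C@@]2(C)[C@H](CC[C@@H](C)CCO[Si](C(C)C)(C(C)C)C(C)C)C(C)=CC[C@@H]2[C@](C)(C(=O)OC)C=1O[Si](CC)(CC)CC
F4 | step 16 | 19-hydroxy triethylsilyl enol ether | C=1C[C@@]2(C)[C@H](CC[C@@H](C)CCO[Si](C(C)C)(C(C)C)C(C)C)C(C)=CC[C@@H]2[C@](C)(CO)C=1O[Si](CC)(CC)CC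
F5 | step 16 | 2-triethylsilyloxy-3-oxo-19-ol | CC[Si](CC)(CC)O[C@H]1C[C@@]2(C)[C@H](CC[C@@H](C)CCO[Si](C(C)C)(C(C)C)C(C)C)C(C)=CC[C@@H]2[C@](C)(CO)C1=O
F6 | step 16 | 2-triethylsilyloxy-3,19-diol with axial 3-OH | CC[Si](CC)(CC)O[C@H]1C[C@@]2(C)[C@H](CC[C@@H](C)CCO[Si](C(C)C)(C(C)C)C(C)C)C(C)=CC[C@@H]2[C@](C)(CO)[C@H]1O
F7 | step 16 | 2,3,19-triol | O[C@H]1C[C@@]2(C)[C@H](CC[C@@H](C)CCO[Si](C(C)C)(C(C)C)C(C)C)C(C)=CC[C@@H]2[C@](C)(CO)[C@H]1O
F8 | step 10 | (6Z,8E,13R) dienyl enol methyl carbonate | COC(=O)c1c(O[Si](C)(C)C(C)(C)C)ccc(C)c1/C=C(\OC(=O)OC)/C(C)=C/CC[C@@H](C)CCO[Si](C(C)C)(C(C)C)C(C)C
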